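**Retrosynthetic overview**

1. Target ⇒ erythro epoxy alcohol 33 (Mitsunobu inversion at C1 with 3‑methylbut‑2‑enoic acid, then desilylation) ⇒ macrocyclic trienoate 30 (ester reduction, hydroxyl‑directed epoxidation of C10=C11).
2. 30 ⇒ acyclic allylic bromide 28 by opening the C8–C9 bond, the CH2–CH2 bond between the allylic carbon on C7 and the carbon next to the oxirane CH: tin‑mediated 11‑endo allyl‑radical macrocyclization, then E1cB loss of acetic acid in the same flask.
3. Enabling feature: with the oxirane read as the C10=C11 alkene and CH2OH as CO2Me, C8–C9 is the central bond of a 1,5‑diene in the eleven‑membered ring. C9 is the primary end of an allylic bromide and C8 the CH2 terminus of a 2‑(1‑acetoxyalkyl)acrylate, two electrophilic carbons joined reductively; the C6 acetate lets both C6 epimers converge on the C6=C7 alkene.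
4. 28 ⇒ geraniol (C4, its CH3, C5, C6 and the whole side chain), ethynylsilane (C2, C3), enal 17 (C1, C9–C11) and methyl acrylate (C7, C8, CH2OH carbon). Copper‑catalysed SN2′ alkynylation sets C4; asymmetric alkenylzinc addition sets C1.
5. Ring order: eleven‑membered carbocycle (step 16), then the oxirane (step 19).

Key step: step 16

Remark: locants follow the carbocycle of the target (C1 = CH–O‑ester, C2=C3, C4 = quaternary carbon, C5, C6=C7 with the CH2OH carbon C7a on C7, C8, C9, C10 and C11 = oxirane carbons, C11 bearing CH3); aldehyde 15 is assumed to be purchasable.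

**Route**

Step 1
Reactants: 1 geraniol
Product: 2 geranyl diethyl phosphate
Conditions: ClP(O)(OEt)2, pyridine, CH2Cl2, 0 °C to rt
Reagents that add atoms: diethyl chlorophosphate, CCOP(=O)(Cl)OCC
Why: Phosphorylation of the primary allylic alcohol should give the leaving group needed for copper‑catalysed allylic substitution.

Step 2
Reactants: 2 geranyl diethyl phosphate, 3 ethynyl(trimethyl)silane
Product: 6 (R)-enyne with the quaternary carbon C4, via lithium (trimethylsilyl)acetylide 4 (not isolated), via alkynylalane 5 (not isolated)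
Conditions: 3, n-BuLi, THF, −78 °C; i-Bu2AlCl, 0 °C; then 2, CuCl2·2H2O (5 mol %), chiral sulfonate-bearing imidazolinium salt (N-heterocyclic carbene precursor, 6 mol %), THF, −15 °C
Reagents that add atoms: none
Why: Copper‑catalysed enantioselective allylic substitution (SN2′) of a γ,γ‑disubstituted allylic phosphate with an alkynylaluminium reagent should attach the alkyne at the methyl‑bearing alkene carbon and create C4; the carbene ligand enantiomer is chosen to give the (R) centre.

Step 3
Reactants: 6 (R)-enyne
Product: 9 (3R)-3-ethynyl-3,7-dimethyloct-6-en-1-ol, via alkylborane 7 (not isolated), via silylalkynol 8 (not isolated)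
Conditions: 9-BBN, THF, 0 °C to rt; then NaOH, H2O2, MeOH/H2O, rt
Reagents that add atoms: hydrogen peroxide, OO
Why: Anti‑Markovnikov hydroboration–oxidation with 9‑BBN should select the monosubstituted vinyl group over the trisubstituted alkene and the silylalkyne, and the alkaline methanolic work‑up should also cleave the C(sp)–Si bond.

Step 4
Reactants: 9 (3R)-3-ethynyl-3,7-dimethyloct-6-en-1-ol
Product: 10 epoxy alcohol (both oxirane epimers)
Conditions: mCPBA, NaHCO3, CH2Cl2, 0 °C
Reagents that add atoms: 3-chloroperoxybenzoic acid, OOC(=O)c1cccc(Cl)c1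
Why: Prilezhaev epoxidation should take place only at the electron‑rich trisubstituted alkene; the uncontrolled oxirane centre is erased in step 5.

Step 5
Reactants: 10 epoxy alcohol
Product: 13 (3R,5E)-3-ethynyl-3,7-dimethyloct-5-ene-1,7-diol, via hydroxy selenide 11 (not isolated), via selenoxide 12 (not isolated)
Conditions: PhSeSePh, NaBH4, EtOH, reflux; then H2O2, THF, 0 °C to rt
Reagents that add atoms: none
Why: Organoselenium epoxide‑to‑allylic‑alcohol transposition: PhSe– should open the oxirane at the secondary carbon, and selenoxide syn‑elimination can only use the chain CH2 hydrogens, which gives the (E)‑alkene next to the tertiary alcohol.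

Step 6
Reactants: 13 diol
Product: 14 bis(triethylsilyl) ether
Conditions: TESOTf, 2,6-lutidine, CH2Cl2, −78 to 0 °C
Reagents that add atoms: triethylsilyl trifluoromethanesulfonate, CC[Si](CC)(CC)OS(=O)(=O)C(F)(F)F
Why: Silyl triflate silylation should protect both the primary and the hindered tertiary hydroxyl group.

Step 7
Reactants: 15 2-[(4-methoxybenzyl)oxy]acetaldehyde, 16 2-(triphenyl-λ5-phosphanylidene)propanal
Product: 17 (2E)-4-[(4-methoxybenzyl)oxy]-2-methylbut-2-enal
Conditions: toluene, 80 °C
Reagents that add atoms: none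
Why: Wittig reaction of a stabilized ylide should give the (E)‑trisubstituted enal, in which C9 is trans to C1.

Step 8
Reactants: 14 bis(triethylsilyl) ether, 17 enal
Product: 20 (1R,4R) bis-allylic alcohol, via alkenylborane 18 (not isolated), via alkenylzinc 19 (not isolated)
Conditions: Cy2BH (from BH3·SMe2 and cyclohexene), toluene, 0 °C to rt; Me2Zn, −78 °C; (+)-MIB (5 mol %); 17, −20 °C; aq. NH4Cl
Reagents that add atoms: none
Why: Hydroboration of the terminal alkyne, boron‑to‑zinc transmetalation and amino‑alcohol‑catalysed alkenylzinc addition should give the (E)‑C2=C3 alkene from syn‑hydroboration and the (1R) carbinol by delivery to the Re face of the aldehyde under control of (+)-MIB.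

Step 9
Reactants: 20 bis-allylic alcohol
Product: 21 C1 acetate
Conditions: Ac2O, pyridine, DMAP (cat.), CH2Cl2, 0 °C to rt
Reagents that add atoms: acetic anhydride, CC(=O)OC(C)=O
Why: Acylation protects C1 with a group that step 17 removes together with the ester reduction.

Step 10
Reactants: 21 C1 acetate
Product: 22 primary alcohol at C6
Conditions: PPTS (cat.), MeOH/CH2Cl2, 0 °C
Reagents that add atoms: none
Why: Acid‑catalysed methanolysis should cleave the primary triethylsilyl ether much faster than the tertiary one and leave the acetate and the PMB ether untouched.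

Step 11
Reactants: 22 primary alcohol
Product: 23 C6 aldehyde
Conditions: Dess–Martin periodinane, NaHCO3, CH2Cl2, 0 °C to rt
Reagents that add atoms: none
Why: Buffered Dess–Martin oxidation should give the aldehyde without touching the alkenes, the acetate or the ethers.

Step 12
Reactants: 23 C6 aldehyde, 24 methyl acrylate
Product: 25 Morita–Baylis–Hillman adduct (both C6 epimers)
Conditions: DABCO (1 equiv), 24 as solvent, rt, several days
Reagents that add atoms: none
Why: The Morita–Baylis–Hillman reaction installs C7, C8 and the ester carbon; the uncontrolled C6 carbinol centre is intended, because step 16 erases it.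

Step 13
Reactants: 25 Morita–Baylis–Hillman adduct
Product: 26 C1,C6 diacetate
Conditions: Ac2O, pyridine, DMAP (cat.), CH2Cl2, 0 °C
Reagents that add atoms: acetic anhydride, CC(=O)OC(C)=O
Why: Acylation turns the C6 hydroxyl into the leaving group for the later E1cB elimination.

Step 14
Reactants: 26 diacetate
Product: 27 C9 allylic alcohol
Conditions: DDQ, CH2Cl2/pH 7 buffer, 0 °C
Reagents that add atoms: none
Why: Oxidative cleavage of the 4‑methoxybenzyl ether (benzylic hydride abstraction, hydrolysis) is orthogonal to the silyl ether and the acetates.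

Step 15
Reactants: 27 C9 allylic alcohol
Product: 28 C9 allylic bromide
Conditions: CBr4, PPh3 (added last, limiting), CH2Cl2, −30 to 0 °C
Reagents that add atoms: carbon tetrabromide, BrC(Br)(Br)Br
Why: The Appel reaction should give the primary allylic bromide by SN2 under neutral conditions that leave the Baylis–Hillman acetate intact.

Step 16
Reactants: 28 C9 allylic bromide
Product: 30 macrocyclic trienoate (1R,4R), via β-acetoxy ester 29 (not isolated)
Conditions: Bu3SnH (1.3 equiv) and AIBN (0.2 equiv) by syringe pump into 28 (2 mM) in benzene, 80 °C; then DBU (3 equiv), 60 °C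
Reagents that add atoms: none
Why: Bu3Sn• abstracts bromine from 28, and the resulting (E)-allyl radical (C9–C10–C11), which is nucleophilic and reacts at its unsubstituted terminus C9, adds to the CH2 terminus C8 of the electron-poor 2-substituted acrylate; the tertiary α-ester radical at C7 takes hydrogen from Bu3SnH to give 29, from which DBU removes acetic acid by an E1cB elimination. The closest known reaction type is the tin hydride-mediated endo macrocyclization of alkyl and allylic radicals onto acrylates and enones, combined with the base-induced elimination of Morita–Baylis–Hillman-type β-acetoxy esters. The eleven-membered carbocycle is closed in the 11-endo-trig mode at C8–C9 and no other ring forms. No new stereocentre remains: C6 and C7 of 29 are erased, so both C6 epimers of 28 and all diastereomers of 29 should converge on one enoate, whose geometry (C5 anti to CO2Me, the ring-cis arrangement of the target) is controlled by A(1,3) strain in the ester enolate during elimination, while C1 and C4 are not touched. The step needs ring closure to be faster than hydrogen transfer to the allyl radical and than intermolecular addition, and attack through C9 instead of C11; the first is secured by syringe-pump addition at high dilution, by the polarity match and by the low rate at which stabilized allyl radicals abstract hydrogen from Bu3SnH, the second by the fully substituted C11 terminus and the preference for the 11- over the 9-membered ring. The two (E)-alkenes, the quaternary carbon C4 and the planar acrylate leave the chain few rotatable bonds, which should help the entropically demanding closure.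

Step 17
Reactants: 30 macrocyclic trienoate
Product: 31 macrocyclic diol (C1–OH, C7a–OH)
Conditions: i-Bu2AlH (6 equiv), CH2Cl2, −78 to −40 °C; aq. KNaC4H4O6
Reagents that add atoms: none
Why: Hydride reduction should convert the enoate into the allylic alcohol by 1,2‑reduction and cleave the C1 acetate in the same operation, without touching the silyl ether.

Step 18
Reactants: 31 macrocyclic diol
Product: 32 C7a tert-butyldimethylsilyl ether
Conditions: TBSCl (1.05 equiv), imidazole, CH2Cl2, −20 °C
Reagents that add atoms: tert-butyldimethylsilyl chloride, CC(C)(C)[Si](C)(C)Cl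
Why: Silylation should select the primary allylic alcohol over the hindered secondary bis‑allylic one, leaving C1–OH as the only directing group.

Step 19
Reactants: 32 C7a silyl ether
Product: 33 erythro epoxy alcohol
Conditions: VO(acac)2 (5 mol %), TBHP (1.5 equiv), CH2Cl2, 0 °C
Reagents that add atoms: tert-butyl hydroperoxide, CC(C)(C)OO
Why: Vanadium‑catalysed hydroxyl‑directed epoxidation should select the trisubstituted C10=C11 alkene, and with the methyl group geminal to the carbinol carbon the vanadate transition state places C1–H next to that methyl (A(1,2) strain), which gives the erythro isomer; from the (1R) carbinol this is the oxirane configuration of the target at C10 and C11.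

Step 20
Reactants: 33 erythro epoxy alcohol, 34 3-methylbut-2-enoic acid
Product: 35 threo epoxy ester (1S)
Conditions: PPh3, DIAD, toluene, 0 °C to rt
Reagents that add atoms: none
Why: Mitsunobu esterification should invert C1 by SN2 displacement of the oxyphosphonium ion (erythro to threo); the neighbouring oxirane disfavours ionisation, and SN2′ attack at C3 is blocked by the quaternary carbon.

Step 21
Reactants: 35 threo epoxy ester
Product: 36 target CNP0248133.1
Conditions: HF·pyridine, pyridine, THF, 0 °C to rt
Reagents that add atoms: none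
Why: Buffered fluoride cleavage should remove the primary and the tertiary silyl ether and leave the oxirane and the ester intact.

**Compound list**

1 | geraniol, (2E)-3,7-dimethylocta-2,6-dien-1-ol | CC(C)=CCC/C(C)=C/CO | starting material
2 | diethyl (2E)-3,7-dimethylocta-2,6-dien-1-yl phosphate | CC(C)=CCC/C(C)=C/COP(=O)(OCC)OCC | intermediate
3 | ethynyl(trimethyl)silane | C#C[Si](C)(C)C | starting material
4 | lithium (trimethylsilyl)acetylide | [Li]C#C[Si](C)(C)C | intermediate
5 | diisobutyl[(trimethylsilyl)ethynyl]aluminium | CC(C)C[Al](CC(C)C)C#C[Si](C)(C)C | intermediate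
6 | [(3R)-3-ethenyl-3,7-dimethyloct-6-en-1-yn-1-yl](trimethyl)silane | C[Si](C)(C)C#C[C@](C)(CCC=C(C)C)C=C | intermediate
7 | 9-{(3S)-3,7-dimethyl-3-[(trimethylsilyl)ethynyl]oct-6-en-1-yl}-9-borabicyclo[3.3.1]nonane (same spatial arrangement as 6; the descriptor changes because boron ranks below carbon) | C[Si](C)(C)C#C[C@](C)(CCC=C(C)C)CCB1C2CCCC1CCC2 | intermediate
8 | (3R)-3,7-dimethyl-3-[(trimethylsilyl)ethynyl]oct-6-en-1-ol | C[Si](C)(C)C#C[C@](C)(CCC=C(C)C)CCO | intermediate
9 | (3R)-3-ethynyl-3,7-dimethyloct-6-en-1-ol | C#C[C@](C)(CCC=C(C)C)CCO | intermediate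
10 | (3R)-5-(3,3-dimethyloxiran-2-yl)-3-ethynyl-3-methylpentan-1-ol, both oxirane epimers | C#C[C@](C)(CCC1OC1(C)C)CCO | intermediate
11 | (3R)-3-ethynyl-3,7-dimethyl-6-(phenylselanyl)octane-1,7-diol, both C6 epimers | C#C[C@](C)(CCC([Se]c1ccccc1)C(C)(C)O)CCO | intermediate
12 | (3R)-3-ethynyl-3,7-dimethyl-6-(phenylseleninyl)octane-1,7-diol | C#C[C@](C)(CCC([Se](=O)c1ccccc1)C(C)(C)O)CCO | intermediate
13 | (3R,5E)-3-ethynyl-3,7-dimethyloct-5-ene-1,7-diol | C#C[C@](C)(C/C=C/C(C)(C)O)CCO | intermediate
14 | (3R,5E)-3-ethynyl-3,7-dimethyl-1,7-bis[(triethylsilyl)oxy]oct-5-ene | C#C[C@](C)(C/C=C/C(C)(C)O[Si](CC)(CC)CC)CCO[Si](CC)(CC)CC | intermediate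
15 | 2-[(4-methoxybenzyl)oxy]acetaldehyde | O=CCOCc1ccc(OC)cc1 | starting material
16 | 2-(triphenyl-λ5-phosphanylidene)propanal | CC(C=O)=P(c1ccccc1)(c1ccccc1)c1ccccc1 | starting material
17 | (2E)-4-[(4-methoxybenzyl)oxy]-2-methylbut-2-enal | O=C/C(C)=C/COCc1ccc(OC)cc1 | intermediate
18 | (E)-alkenyl(dicyclohexyl)borane from 14, boron on C2, (4R) | C1CCCCC1B(C1CCCCC1)/C=C/[C@](C)(C/C=C/C(C)(C)O[Si](CC)(CC)CC)CCO[Si](CC)(CC)CC | intermediate
19 | (E)-alkenyl(methyl)zinc from 18, zinc on C2, (4R) | C[Zn]/C=C/[C@](C)(C/C=C/C(C)(C)O[Si](CC)(CC)CC)CCO[Si](CC)(CC)CC | intermediate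
20 | (2E,4R,5E,7R,9E)-1-[(4-methoxybenzyl)oxy]-3,7,11-trimethyl-11-[(triethylsilyl)oxy]-7-{2-[(triethylsilyl)oxy]ethyl}dodeca-2,5,9-trien-4-ol; ring locants (1R,4R) | O[C@@H](/C(C)=C/COCc1ccc(OC)cc1)/C=C/[C@](C)(C/C=C/C(C)(C)O[Si](CC)(CC)CC)CCO[Si](CC)(CC)CC | intermediate
21 | acetate of 20 at C1, (1R,4R) | CC(=O)O[C@@H](/C(C)=C/COCc1ccc(OC)cc1)/C=C/[C@](C)(C/C=C/C(C)(C)O[Si](CC)(CC)CC)CCO[Si](CC)(CC)CC | intermediate
22 | 21 with free primary hydroxyl at C6, (1R,4R) | CC(=O)O[C@@H](/C(C)=C/COCc1ccc(OC)cc1)/C=C/[C@](C)(C/C=C/C(C)(C)O[Si](CC)(CC)CC)CCO | intermediate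
23 | C6 aldehyde, (1R,4R) | CC(=O)O[C@@H](/C(C)=C/COCc1ccc(OC)cc1)/C=C/[C@](C)(C/C=C/C(C)(C)O[Si](CC)(CC)CC)CC=O | intermediate
24 | methyl acrylate | C=CC(=O)OC | starting material
25 | Morita–Baylis–Hillman adduct: methyl 2-methylidene-3-hydroxy ester (C6–OH, C7=C8H2), (1R,4R), both C6 epimers | CC(=O)O[C@@H](/C(C)=C/COCc1ccc(OC)cc1)/C=C/[C@](C)(C/C=C/C(C)(C)O[Si](CC)(CC)CC)CC(O)C(=C)C(=O)OC | intermediate
26 | C6 acetate of 25, (1R,4R), both C6 epimers | CC(=O)O[C@@H](/C(C)=C/COCc1ccc(OC)cc1)/C=C/[C@](C)(C/C=C/C(C)(C)O[Si](CC)(CC)CC)CC(OC(C)=O)C(=C)C(=O)OC | intermediate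
27 | C9 primary allylic alcohol, (1R,4R), both C6 epimers | CC(=O)O[C@@H](/C(C)=C/CO)/C=C/[C@](C)(C/C=C/C(C)(C)O[Si](CC)(CC)CC)CC(OC(C)=O)C(=C)C(=O)OC | intermediate
28 | C9 allylic bromide with C1 and C6 acetates, (1R,4R,10E), both C6 epimers | CC(=O)O[C@@H](/C(C)=C/CBr)/C=C/[C@](C)(C/C=C/C(C)(C)O[Si](CC)(CC)CC)CC(OC(C)=O)C(=C)C(=O)OC | intermediate
29 | eleven-membered β-acetoxy ester (C6–OAc, C7–CO2Me), (1R,4R,2E,10E), mixture at C6 and C7 | C1/C=C(C)/[C@H](OC(C)=O)/C=C/[C@](C)(C/C=C/C(C)(C)O[Si](CC)(CC)CC)CC(OC(C)=O)C(C(=O)OC)C1 | intermediate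
30 | macrocyclic trienoate: methyl ester on C7, C1 acetate, (1R,4R,2E,6E,10E) | C1/C=C(C)/[C@H](OC(C)=O)/C=C/[C@](C)(C/C=C/C(C)(C)O[Si](CC)(CC)CC)C/C=C(/C(=O)OC)C1 | intermediate
31 | macrocyclic diol (C1–OH, C7a–OH), (1R,4R,2E,6E,10E) | C1/C=C(C)/[C@H](O)/C=C/[C@](C)(C/C=C/C(C)(C)O[Si](CC)(CC)CC)C/C=C(/CO)C1 | intermediate
32 | C7a tert-butyldimethylsilyl ether of 31, (1R,4R) | C1/C=C(C)/[C@H](O)/C=C/[C@](C)(C/C=C/C(C)(C)O[Si](CC)(CC)CC)C/C=C(/CO[Si](C)(C)C(C)(C)C)C1 | intermediate
33 | erythro epoxy alcohol, (1R,4R,10R,11R); oxirane arranged as in the target, C11 is formally R only because of the free hydroxyl group | O[C@@H]1/C=C/[C@](C)(C/C=C/C(C)(C)O[Si](CC)(CC)CC)C/C=C(/CO[Si](C)(C)C(C)(C)C)CC[C@H]2O[C@]12C | intermediate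
34 | 3-methylbut-2-enoic acid | CC(C)=CC(=O)O | starting material
35 | bis-silylated target, (1S,4R,10R,11S) | CC(C)=CC(=O)O[C@H]1/C=C/[C@](C)(C/C=C/C(C)(C)O[Si](CC)(CC)CC)C/C=C(/CO[Si](C)(C)C(C)(C)C)CC[C@H]2O[C@]12C | intermediate
36 | CNP0248133.1, (1S,4R,10R,11S) | CC(C)=CC(=O)O[C@H]1/C=C/[C@](C)(C/C=C/C(C)(C)O)C/C=C(/CO)CC[C@H]2O[C@]12C | target

**Totals**

Total step count: 21. Longest linear sequence: 20 steps (steps 1–6 and 8–21, from geraniol).

**Steps most likely to fail**

Step 16. Hydrogen transfer to the allyl radical and intermolecular radical addition may outrun closure of the eleven‑membered ring. The fallback sets out from 28 and comes back at 30. LiBr in THF should exchange the activated acetate of 28 for bromide by SN2′ substitution with allylic transposition, giving the bis(allylic bromide) F1, a methyl (2Z)-2-(bromomethyl)enoate. Slow addition of F1 to zerovalent nickel, Ni(cod)2, in N‑methylpyrrolidone at 50 °C and high dilution should couple the two primary allylic termini C8 and C9 through a bis(π‑allyl)nickel intermediate, the classical intramolecular allyl–allyl coupling for eleven‑membered 1,5‑dienes, and give 30 directly.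

Step 20. The SN2 displacement at the ring‑embedded, α‑branched oxyphosphonium centre may be slow, so that elimination or ionisation with loss of stereochemical integrity competes. The fallback sets out from 33 and comes back at 35. Dess–Martin oxidation of 33 should give the epoxy enone F2. Corey–Bakshi–Shibata reduction (BH3·SMe2, the oxazaborolidine enantiomer that delivers hydride to the ketone face leading to the (1S) carbinol) should give the threo epoxy alcohol F3 under reagent control. Yamaguchi esterification of F3 with acid 34 (2,4,6‑trichlorobenzoyl chloride, Et3N; then DMAP) should give 35 with retention at C1.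

Step 19. The macrocycle may not populate the conformer needed for vanadium delivery, which would erode facial selectivity, and oxidation of the bis‑allylic alcohol to the dienone may compete. The fallback sets out from 32 and comes back at 33. Stereocontrol is moved from the substrate to the reagent by a Sharpless asymmetric epoxidation in its matched, kinetic‑resolution sense: Ti(OiPr)4, D‑(−)‑diisopropyl tartrate, TBHP, 4 Å molecular sieves, CH2Cl2, −20 °C. For a (1R) carbinol whose reacting alkene is the higher‑ranked substituent this tartrate is the fast‑reacting combination and should give the erythro epoxide 33, while the same complex is mismatched for the C2=C3 alkene. No compound outside the list is formed (F0).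

**Further compounds**

F1 | step 16 | bis(allylic bromide): methyl (2Z)-2-(bromomethyl)enoate with C9 bromide and C1 acetate, (1R,4R) | CC(=O)O[C@@H](/C(C)=C/CBr)/C=C/[C@](C)(C/C=C/C(C)(C)O[Si](CC)(CC)CC)C/C=C(/C(=O)OC)CBr
F2 | step 20 | macrocyclic epoxy enone (C1 ketone), oxirane as in 33 | O=C1/C=C/[C@](C)(C/C=C/C(C)(C)O[Si](CC)(CC)CC)C/C=C(/CO[Si](C)(C)C(C)(C)C)CC[C@H]2O[C@]12C
F3 | step 20 | threo epoxy alcohol, C1 epimer of 33, (1S) | O[C@H]1/C=C/[C@](C)(C/C=C/C(C)(C)O[Si](CC)(CC)CC)C/C=C(/CO[Si](C)(C)C(C)(C)C)CC[C@H]2O[C@]12C
F0 | step 19 | none | none
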